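## Retrosynthetic overview

1. Target 23 ⇐ silyl ether 22 ⇐ iodolactone 19: the C7 alkoxide closes a C7–C8 epoxide and tiglic acid reopens it at C8 (double inversion). 19 ⇐ acid 18 by iodolactonisation; the γ-lactone is the last ring formed.
2. 18 ⇐ allylic propanoate 15 by Ireland–Claisen rearrangement (C3a–C3 bond, both stereocentres), with the crotonoyl group carried as a 1-methoxyallenyl group.
3. 15 ⇐ epoxy ketone 7 by addition of lithiated 1-methoxybuta-1,2-diene (quaternary C7) and epoxide-to-allylic-alcohol isomerisation.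
4. 7 ⇐ enone 3 by amine-salt-catalysed asymmetric epoxidation and α'-methylation.
5. 3 ⇐ meso ketone 1 by a Brønsted-acid-organocatalysed desymmetrising enol silylation/ring opening; the cycloheptane is present from the start.

Assumption: 1 and 8 are bought (8 is otherwise one step from but-2-yn-1-ol); locants in the Why lines are those of the target named as a cyclohepta[b]furan-2-one (C3, C3a, C4–C8, C8a).

## Route

Step 1
Reactants: 1 8-oxabicyclo[3.2.1]octan-3-one
Product: 3 (6R)-6-[(tert-butyldimethylsilyl)oxy]cyclohept-2-en-1-one, via silyl enol ether 2 (not isolated)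
Conditions: IDPi Brønsted acid (3 mol%; imidodiphosphorimidate from two homochiral 3,3'-bis[3,5-bis(trifluoromethyl)phenyl]-1,1'-bi-2-naphthol units with P=NSO2CF3 groups, whichever antipode is the one giving (R)-3), allyl-TBS (1.2 equiv), PhMe, −40 → 0 °C
Reagents that add atoms: allyl(tert-butyl)dimethylsilane, C=CC[Si](C)(C)C(C)(C)C
Why: Proposed new method: the allylsilane silylates the confined acid (propene is lost), the TBS-oxocarbenium ion of meso-1 is deprotonated inside the chiral anion at one of the two enantiotopic α-CH2 groups, and the same silylium species then silylates the bridging ether oxygen of enol silane 2 and triggers β-alkoxy elimination (retro-oxa-Michael) to 3, irreversibly because the oxygen leaves as a silyl ether, so the choice of α-CH2 fixes C5 as R; the closest known reactions are the IDPi-catalysed desymmetrising enol silane synthesis from 4-substituted cyclohexanones with allylsilanes and the stoichiometric silyl triflate/amine (or chiral lithium amide) ring opening of this same ketone.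

Step 2
Reactants: 3 (6R)-6-[(tert-butyldimethylsilyl)oxy]cyclohept-2-en-1-one
Product: 4 (1R,4R,7R)-4-[(tert-butyldimethylsilyl)oxy]-8-oxabicyclo[5.1.0]octan-2-one
Conditions: 9-amino(9-deoxy)epi-quinidine·2CF3CO2H (10 mol%; or the quinine-derived pseudoenantiomer, whichever gives the 1R,7R epoxide), 50% aq. H2O2, dioxane, 30 °C
Reagents that add atoms: hydrogen peroxide, OO
Why: Weitz–Scheffer epoxidation under iminium catalysis by a primary cinchona amine salt (known for simple cyclic enones in high ee), so the catalyst, not the remote silyl ether, fixes the C8–C8a epoxide on the face anti to the C5 oxygen.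

Step 3
Reactants: 4 epoxy ketone, 5 iodomethane
Product: 7 (1R,3S,4R,7R)-4-[(tert-butyldimethylsilyl)oxy]-3-methyl-8-oxabicyclo[5.1.0]octan-2-one, via lithium enolate 6 (not isolated)
Conditions: LiN(i-Pr)2, THF, −78 °C; MeI, DMPU, −78 → −40 °C
Reagents that add atoms: iodomethane (5), CI; lithium diisopropylamide, [Li]N(C(C)C)C(C)C (its lithium stays only in 6)
Why: kinetic α'-enolate alkylation in which iodomethane approaches C6 anti to the adjacent silyloxy group, giving the 5,6-trans product, expected also to be the more stable epimer.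

Step 4
Reactants: 8 1-methoxybut-2-yne
Product: 9 1-methoxybuta-1,2-diene (racemic allene axis)
Conditions: KOt-Bu (10 mol%), neat, 70 °C; distil
Reagents that add atoms: none
Why: base-catalysed propargyl-to-allenyl ether prototropic isomerisation, stopped at the allene by distilling it out (the racemic allene axis disappears in step 8).

Step 5
Reactants: 7 methylated epoxy ketone, 9 1-methoxybuta-1,2-diene
Product: 12 tert-butyl{[(1R,2S,3S,4R,7R)-2-(1-methoxybuta-1,2-dien-1-yl)-3-methyl-2-[(trimethylsilyl)oxy]-8-oxabicyclo[5.1.0]octan-4-yl]oxy}dimethylsilane (both allene-axis epimers), via 1-lithio-1-methoxybuta-1,2-diene 10 (not isolated), via lithium alkoxide 11 (not isolated)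
Conditions: 9, n-BuLi, THF, −40 °C; 7, −78 °C; TMSCl, Et3N, −78 → 0 °C
Reagents that add atoms: chlorotrimethylsilane, C[Si](C)(C)Cl; n-butyllithium, [Li]CCCC (its lithium stays only in 10 and 11)
Why: 1,2-addition of a lithiated alkoxyallene (a crotonoyl anion equivalent) to the ketone from the face opposite to the cis-disposed epoxide oxygen and C6 methyl sets quaternary C7 with its oxygen cis to both, and the alkoxide is capped in the same flask as the trimethylsilyl ether.

Step 6
Reactants: 12 epoxy bis-silyl ether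
Product: 13 (1R,5R,6S,7S)-5-[(tert-butyldimethylsilyl)oxy]-7-(1-methoxybuta-1,2-dien-1-yl)-6-methyl-7-[(trimethylsilyl)oxy]cyclohept-2-en-1-ol
Conditions: Et2AlCl, lithium 2,2,6,6-tetramethylpiperidide (4 equiv each, gives diethylaluminium 2,2,6,6-tetramethylpiperidide in situ), PhMe, 0 °C; aq. potassium sodium tartrate
Reagents that add atoms: none
Why: aluminium amide isomerisation of an epoxide to an allylic alcohol (Yamamoto) by syn removal of the only β-hydrogen available (on C3a), which breaks the C8a–O bond and leaves the C8–O bond and its configuration untouched.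

Step 7
Reactants: 13 allylic alcohol, 14 propanoyl chloride
Product: 15 (1R,5R,6S,7S)-5-[(tert-butyldimethylsilyl)oxy]-7-(1-methoxybuta-1,2-dien-1-yl)-6-methyl-7-[(trimethylsilyl)oxy]cyclohept-2-en-1-yl propanoate
Conditions: EtCOCl, pyridine, DMAP (cat.), CH2Cl2, 0 °C → rt
Reagents that add atoms: propanoyl chloride (14), CCC(=O)Cl
Why: DMAP-catalysed acylation of the only free hydroxyl.

Step 8
Reactants: 15 allylic propanoate
Product: 18 (2R)-2-[(1R,4R,5S,6R)-4-[(2E)-but-2-enoyl]-6-[(tert-butyldimethylsilyl)oxy]-4-hydroxy-5-methylcyclohept-2-en-1-yl]propanoic acid, via silyl ketene acetal 16 (not isolated), via trimethylsilyl ester 17 (not isolated)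
Conditions: TMSCl/Et3N, then LiN(i-Pr)2, THF, −78 °C (in situ trapping); → 50 °C; then 1 M aq. HCl, THF, 0 °C
Reagents that add atoms: water, O; chlorotrimethylsilane, C[Si](C)(C)Cl (its silyl groups stay only in 16 and 17)
Why: Ireland–Claisen rearrangement in which the (E)-silyl ketene acetal from kinetic enolisation rearranges suprafacially from the C8 oxygen to the same face of C3a through the boat-like transition state usual for cycloalkenyl esters (the chair is disfavoured by the C7 silyloxy group), which sets C3a and places the C3 methyl over the ring (3R), and the acidic work-up hydrolyses the silyl ester, the tertiary silyl ether and the methoxyallene to the (E)-enone.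

Step 9
Reactants: 18 hydroxy enone acid
Product: 19 (3R,3aS,5R,6S,7R,8S,8aR)-7-[(2E)-but-2-enoyl]-5-[(tert-butyldimethylsilyl)oxy]-7-hydroxy-8-iodo-3,6-dimethyloctahydro-2H-cyclohepta[b]furan-2-one
Conditions: I2, NaHCO3, MeCN–H2O, 0 °C, dark
Reagents that add atoms: iodine, II
Why: iodolactonisation in which the carboxylate closes 5-exo onto C8a from the face of its own side chain (cis-fused lactone) while iodine ends anti on C8, trans to the C7 hydroxyl.

Step 10
Reactants: 19 iodolactone, 20 (2E)-2-methylbut-2-enoic acid (tiglic acid)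
Product: 22 (3R,3aS,5R,6S,7S,8S,8aR)-7-[(2E)-but-2-enoyl]-5-[(tert-butyldimethylsilyl)oxy]-7-hydroxy-3,6-dimethyl-2-oxooctahydro-2H-cyclohepta[b]furan-8-yl (2E)-2-methylbut-2-enoate, via epoxy ketone 21 (not isolated)
Conditions: Cs2CO3 (1.1 equiv), MeCN, 0 °C → rt; then tiglic acid (6 equiv), 60 °C
Reagents that add atoms: (2E)-2-methylbut-2-enoic acid (20), C/C=C(\C)C(=O)O
Why: the C7 alkoxide displaces the anti iodide (intramolecular Williamson closure, first inversion at C8) and tiglic acid/caesium tiglate then opens the trisubstituted epoxy ketone at its only accessible carbon, secondary C8 (second inversion), so the tiglate arrives with net retention, trans to the C7 hydroxyl.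

Step 11
Reactants: 22 silyl-protected tiglate
Product: 23 (3R,3aS,5R,6S,7S,8S,8aR)-7-[(2E)-but-2-enoyl]-5,7-dihydroxy-3,6-dimethyl-2-oxooctahydro-2H-cyclohepta[b]furan-8-yl (2E)-2-methylbut-2-enoate (CNP0183494.2)
Conditions: HF·pyridine, THF, 0 °C → rt
Reagents that add atoms: none
Why: fluoride cleavage of the silyl ether under non-basic conditions that spare the tiglate, the lactone and the α-hydroxy enone.

## Compound list

1 | 8-oxabicyclo[3.2.1]octan-3-one (meso, 1R,5S) | O=C1C[C@H]2CC[C@@H](C1)O2 | starting material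
2 | tert-butyl(dimethyl){[(1S,5R)-8-oxabicyclo[3.2.1]oct-2-en-3-yl]oxy}silane | CC(C)(C)[Si](C)(C)OC=1C[C@H]2CC[C@H](O2)C=1 | intermediate
3 | (6R)-6-[(tert-butyldimethylsilyl)oxy]cyclohept-2-en-1-one | O=C1C[C@H](O[Si](C)(C)C(C)(C)C)CCC=C1 | intermediate
4 | (1R,4R,7R)-4-[(tert-butyldimethylsilyl)oxy]-8-oxabicyclo[5.1.0]octan-2-one | O=C1C[C@H](O[Si](C)(C)C(C)(C)C)CC[C@H]2O[C@@H]12 | intermediate
5 | iodomethane | CI | starting material
6 | lithium (1R,4R,7R)-4-[(tert-butyldimethylsilyl)oxy]-8-oxabicyclo[5.1.0]oct-2-en-2-olate | [Li+].[O-]C1=C[C@H](O[Si](C)(C)C(C)(C)C)CC[C@H]2O[C@@H]12 | intermediate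
7 | (1R,3S,4R,7R)-4-[(tert-butyldimethylsilyl)oxy]-3-methyl-8-oxabicyclo[5.1.0]octan-2-one | O=C1[C@@H](C)[C@H](O[Si](C)(C)C(C)(C)C)CC[C@H]2O[C@@H]12 | intermediate
8 | 1-methoxybut-2-yne | COCC#CC | starting material
9 | 1-methoxybuta-1,2-diene (racemic allene axis) | COC=C=CC | intermediate
10 | 1-lithio-1-methoxybuta-1,2-diene | [Li]C(OC)=C=CC | intermediate
11 | lithium (1R,2S,3S,4R,7R)-4-[(tert-butyldimethylsilyl)oxy]-2-(1-methoxybuta-1,2-dien-1-yl)-3-methyl-8-oxabicyclo[5.1.0]octan-2-olate | COC(=C=CC)[C@]1([O-])[C@@H](C)[C@H](O[Si](C)(C)C(C)(C)C)CC[C@H]2O[C@@H]12.[Li+] | intermediate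
12 | tert-butyl{[(1R,2S,3S,4R,7R)-2-(1-methoxybuta-1,2-dien-1-yl)-3-methyl-2-[(trimethylsilyl)oxy]-8-oxabicyclo[5.1.0]octan-4-yl]oxy}dimethylsilane (both allene-axis epimers) | COC(=C=CC)[C@]1(O[Si](C)(C)C)[C@@H](C)[C@H](O[Si](C)(C)C(C)(C)C)CC[C@H]2O[C@@H]12 | intermediate
13 | (1R,5R,6S,7S)-5-[(tert-butyldimethylsilyl)oxy]-7-(1-methoxybuta-1,2-dien-1-yl)-6-methyl-7-[(trimethylsilyl)oxy]cyclohept-2-en-1-ol | COC(=C=CC)[C@]1(O[Si](C)(C)C)[C@@H](C)[C@H](O[Si](C)(C)C(C)(C)C)CC=C[C@H]1O | intermediate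
14 | propanoyl chloride | CCC(=O)Cl | starting material
15 | (1R,5R,6S,7S)-5-[(tert-butyldimethylsilyl)oxy]-7-(1-methoxybuta-1,2-dien-1-yl)-6-methyl-7-[(trimethylsilyl)oxy]cyclohept-2-en-1-yl propanoate | COC(=C=CC)[C@]1(O[Si](C)(C)C)[C@@H](C)[C@H](O[Si](C)(C)C(C)(C)C)CC=C[C@H]1OC(=O)CC | intermediate
16 | (E)-O-trimethylsilyl ketene acetal of 15 (methyl cis to the ring oxygen) | COC(=C=CC)[C@]1(O[Si](C)(C)C)[C@@H](C)[C@H](O[Si](C)(C)C(C)(C)C)CC=C[C@H]1O/C(O[Si](C)(C)C)=C\C | intermediate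
17 | trimethylsilyl (2R)-2-[(1R,4R,5S,6R)-6-[(tert-butyldimethylsilyl)oxy]-4-(1-methoxybuta-1,2-dien-1-yl)-5-methyl-4-[(trimethylsilyl)oxy]cyclohept-2-en-1-yl]propanoate | COC(=C=CC)[C@]1(O[Si](C)(C)C)[C@@H](C)[C@H](O[Si](C)(C)C(C)(C)C)C[C@@H]([C@@H](C)C(=O)O[Si](C)(C)C)C=C1 | intermediate
18 | (2R)-2-[(1R,4R,5S,6R)-4-[(2E)-but-2-enoyl]-6-[(tert-butyldimethylsilyl)oxy]-4-hydroxy-5-methylcyclohept-2-en-1-yl]propanoic acid | C/C=C/C(=O)[C@]1(O)[C@@H](C)[C@H](O[Si](C)(C)C(C)(C)C)C[C@@H]([C@@H](C)C(=O)O)C=C1 | intermediate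
19 | (3R,3aS,5R,6S,7R,8S,8aR)-7-[(2E)-but-2-enoyl]-5-[(tert-butyldimethylsilyl)oxy]-7-hydroxy-8-iodo-3,6-dimethyloctahydro-2H-cyclohepta[b]furan-2-one | C/C=C/C(=O)[C@]1(O)[C@@H](C)[C@H](O[Si](C)(C)C(C)(C)C)C[C@@H]2[C@@H](OC(=O)[C@@H]2C)[C@@H]1I | intermediate
20 | (2E)-2-methylbut-2-enoic acid (tiglic acid) | C/C=C(\C)C(=O)O | starting material
21 | (3R,3aS,5R,6S,7S,8R,8aR)-7-[(2E)-but-2-enoyl]-5-[(tert-butyldimethylsilyl)oxy]-7,8-epoxy-3,6-dimethyloctahydro-2H-cyclohepta[b]furan-2-one (epoxide oxygen on the face of the lactone oxygen) | C/C=C/C(=O)[C@]13[C@@H](C)[C@H](O[Si](C)(C)C(C)(C)C)C[C@@H]2[C@@H](OC(=O)[C@@H]2C)[C@H]1O3 | intermediate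
22 | (3R,3aS,5R,6S,7S,8S,8aR)-7-[(2E)-but-2-enoyl]-5-[(tert-butyldimethylsilyl)oxy]-7-hydroxy-3,6-dimethyl-2-oxooctahydro-2H-cyclohepta[b]furan-8-yl (2E)-2-methylbut-2-enoate | C/C=C/C(=O)[C@]1(O)[C@@H](C)[C@H](O[Si](C)(C)C(C)(C)C)C[C@@H]2[C@@H](OC(=O)[C@@H]2C)[C@@H]1OC(=O)/C(C)=C/C | intermediate
23 | (3R,3aS,5R,6S,7S,8S,8aR)-7-[(2E)-but-2-enoyl]-5,7-dihydroxy-3,6-dimethyl-2-oxooctahydro-2H-cyclohepta[b]furan-8-yl (2E)-2-methylbut-2-enoate | C/C=C/C(=O)[C@]1(O)[C@@H](C)[C@H](O)C[C@@H]2[C@@H](OC(=O)[C@@H]2C)[C@@H]1OC(=O)/C(C)=C/C | target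

## Step count and risks

Total steps: 11. Longest linear sequence: 10 (steps 1–3 and 5–11; step 4 makes the allene reagent).

Three steps most likely to fail:

**Step 1 (the new desymmetrising ring opening).** The enantioselectivity on this bridged ketone is untested and the product enone could be silylated further. Fallback with known chemistry: from 1, t-BuMe2SiOTf/Et3N in CH2Cl2 gives racemic 6-[(tert-butyldimethylsilyl)oxy]cyclohept-2-en-1-one F1 by the known ring opening through the silyl enol ether. The amine-salt/H2O2 epoxidation of step 2, whose facial selectivity is set by the catalyst, then turns the two enantiomers into diastereomers: 4 from the R enantiomer and (1R,4S,7R)-4-[(tert-butyldimethylsilyl)oxy]-8-oxabicyclo[5.1.0]octan-2-one F2 from the S enantiomer. These are separated on silica and the route is rejoined at 4, with at most half of the material.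

**Step 8 (Ireland–Claisen next to the quaternary C7).** The rearrangement may be slow and the C3 ratio depends on boat versus chair. Fallback: from 13 (step 7 is then not needed), heating with 1,1-dimethoxy-N,N-dimethylpropan-1-amine in xylene at 140 °C (Eschenmoser–Claisen, neutral, no ester enolate) gives (2R)-2-[(1R,4R,5S,6R)-6-[(tert-butyldimethylsilyl)oxy]-4-(1-methoxybuta-1,2-dien-1-yl)-5-methyl-4-[(trimethylsilyl)oxy]cyclohept-2-en-1-yl]-N,N-dimethylpropanamide F3. Treatment with 1 M HCl in THF unmasks it to (2R)-2-[(1R,4R,5S,6R)-4-[(2E)-but-2-enoyl]-6-[(tert-butyldimethylsilyl)oxy]-4-hydroxy-5-methylcyclohept-2-en-1-yl]-N,N-dimethylpropanamide F4. Iodolactonisation of this γ,δ-unsaturated amide (I2, THF–H2O, loss of dimethylamine) returns to the route at 19.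

**Step 10 (carboxylate opening at hindered C8).** The opening may be slow and acyl migration or furanone formation from the α-hydroxy enone could compete. Fallback: from 18, Et3SiOTf/2,6-lutidine gives (2R)-2-[(1R,4R,5S,6R)-4-[(2E)-but-2-enoyl]-6-[(tert-butyldimethylsilyl)oxy]-5-methyl-4-[(triethylsilyl)oxy]cyclohept-2-en-1-yl]propanoic acid F5. Buffered mCPBA epoxidises it on the face opposite to the silyloxy group and the side chain to give the 2,3-epoxy acid F6. This lactonises with CSA to (3R,3aS,5R,6S,7S,8S,8aR)-7-[(2E)-but-2-enoyl]-5-[(tert-butyldimethylsilyl)oxy]-8-hydroxy-3,6-dimethyl-7-[(triethylsilyl)oxy]octahydro-2H-cyclohepta[b]furan-2-one F7; the other epoxide cannot lactonise and is removed. Yamaguchi esterification (tiglic acid, 2,4,6-trichlorobenzoyl chloride, Et3N, DMAP) gives the 8-yl (2E)-2-methylbut-2-enoate of F7 with both silyl ethers retained F8, and HF·pyridine removes both silyl groups, returning at 23.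

## Further compounds

F1 | step 1 | racemic 6-[(tert-butyldimethylsilyl)oxy]cyclohept-2-en-1-one | O=C1CC(O[Si](C)(C)C(C)(C)C)CCC=C1
F2 | step 1 | (1R,4S,7R)-4-[(tert-butyldimethylsilyl)oxy]-8-oxabicyclo[5.1.0]octan-2-one | O=C1C[C@@H](O[Si](C)(C)C(C)(C)C)CC[C@H]2O[C@@H]12
F3 | step 8 | (2R)-2-[(1R,4R,5S,6R)-6-[(tert-butyldimethylsilyl)oxy]-4-(1-methoxybuta-1,2-dien-1-yl)-5-methyl-4-[(trimethylsilyl)oxy]cyclohept-2-en-1-yl]-N,N-dimethylpropanamide | COC(=C=CC)[C@]1(O[Si](C)(C)C)[C@@H](C)[C@H](O[Si](C)(C)C(C)(C)C)C[C@@H]([C@@H](C)C(=O)N(C)C)C=C1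
F4 | step 8 | (2R)-2-[(1R,4R,5S,6R)-4-[(2E)-but-2-enoyl]-6-[(tert-butyldimethylsilyl)oxy]-4-hydroxy-5-methylcyclohept-2-en-1-yl]-N,N-dimethylpropanamide | C/C=C/C(=O)[C@]1(O)[C@@H](C)[C@H](O[Si](C)(C)C(C)(C)C)C[C@@H]([C@@H](C)C(=O)N(C)C)C=C1
F5 | step 10 | (2R)-2-[(1R,4R,5S,6R)-4-[(2E)-but-2-enoyl]-6-[(tert-butyldimethylsilyl)oxy]-5-methyl-4-[(triethylsilyl)oxy]cyclohept-2-en-1-yl]propanoic acid | C/C=C/C(=O)[C@]1(O[Si](CC)(CC)CC)[C@@H](C)[C@H](O[Si](C)(C)C(C)(C)C)C[C@@H]([C@@H](C)C(=O)O)C=C1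
F6 | step 10 | 2,3-epoxide of F5 (epoxide oxygen anti to the triethylsilyloxy group and the propanoic acid side chain) | C/C=C/C(=O)[C@]1(O[Si](CC)(CC)CC)[C@@H](C)[C@H](O[Si](C)(C)C(C)(C)C)C[C@@H]([C@@H](C)C(=O)O)[C@@H]2O[C@H]12
F7 | step 10 | (3R,3aS,5R,6S,7S,8S,8aR)-7-[(2E)-but-2-enoyl]-5-[(tert-butyldimethylsilyl)oxy]-8-hydroxy-3,6-dimethyl-7-[(triethylsilyl)oxy]octahydro-2H-cyclohepta[b]furan-2-one | C/C=C/C(=O)[C@]1(O[Si](CC)(CC)CC)[C@@H](C)[C@H](O[Si](C)(C)C(C)(C)C)C[C@@H]2[C@@H](OC(=O)[C@@H]2C)[C@@H]1O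
F8 | step 10 | (3R,3aS,5R,6S,7S,8S,8aR)-7-[(2E)-but-2-enoyl]-5-[(tert-butyldimethylsilyl)oxy]-3,6-dimethyl-2-oxo-7-[(triethylsilyl)oxy]octahydro-2H-cyclohepta[b]furan-8-yl (2E)-2-methylbut-2-enoate | C/C=C/C(=O)[C@]1(O[Si](CC)(CC)CC)[C@@H](C)[C@H](O[Si](C)(C)C(C)(C)C)C[C@@H]2[C@@H](OC(=O)[C@@H]2C)[C@@H]1OC(=O)/C(C)=C/C
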